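How much target does the north-east run hold after 17 min, charged like the south-west run but with less free catalyst than any run so far? I took the settings one at a time, first by hand and then against the readings.

| flask | substrate | reagent | free catalyst | time |
|---|---|---|---|---|
| south-west | 0.400 M | 0.320 M | 0.00800 M |  |
| north | 0.240 M | 0.160 M | 0.00800 M |  |
| west | 1.20 M | 0.320 M | 0.00800 M |  |
| south-east | 0.400 M | 0.320 M | 0.00400 M |  |
| north-east | 0.400 M | 0.320 M | 0.00170 M | 17 min |

| run | time / min | [target] / M |
|---|---|---|
| south-west run | 0.68 | 0.0083 |
| south-west run | 1.2 | 0.0177 |
| south-west run | 2.0 | 0.0259 |
| south-west run | 3.4 | 0.0431 |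
| south-west run | 5.8 | 0.0735 |
| south-west run | 9.9 | 0.1212 |
| south-west run | 17 | 0.1975 |
| north run | 0.68 | 0.0068 |
| north run | 1.2 | 0.0116 |
| north run | 2.0 | 0.0193 |
| north run | 3.4 | 0.0351 |
| north run | 5.8 | 0.0577 |
| north run | 9.9 | 0.0960 |
| north run | 17 | 0.1481 |
| west run | 0.68 | 0.0168 |
| west run | 1.2 | 0.0324 |
| west run | 2.0 | 0.0534 |
| west run | 3.4 | 0.0876 |
| west run | 5.8 | 0.1402 |
| west run | 9.9 | 0.2053 |
| west run | 17 | 0.2700 |
| south-east run | 0.68 | 0.0064 |
| south-east run | 1.2 | 0.0093 |
| south-east run | 2.0 | 0.0169 |
| south-east run | 3.4 | 0.0289 |
| south-east run | 5.8 | 0.0485 |
| south-east run | 9.9 | 0.0806 |
| south-east run | 17 | 0.1301 |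

(readings scatter by 0.001 M)

1. reaction order in [substrate] at the outset, round the charge of the south-west run, defined at two percent of the substrate turned into target (one fixed amount of target, the same in the runs compared)
2. reaction order in [free catalyst] at the outset, round the charge of the south-west run, defined at two percent of the substrate turned into target
3. the north run starts with 0.160 M less of substrate and of reagent than the south-west run, and with no target. Compared where both hold the same amount of substrate, once fifteen percent of what the north run was charged with has turned into target, is the north run faster, slower or alike (within a tenth)?
4. target in the north-east run at 17 min, as a share of the substrate charged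

- Overall: substrate + reagent -> target, with free catalyst as catalyst.
- Constant volume, constant temperature.
- A reading of a species includes what of it is bound.
- "The second partner" is reagent.
- An order is taken over about fifteen percent of the charge, up and down.

1. Reagent. Each target takes one substrate and one reagent, so in the south-west run, counting what is bound, c(substrate) minus c(reagent) stays at 0.0800 M. Reagent is the limiting reagent there, so target can reach 0.320 M at most. The north-east run has the same charge, which makes its ceiling 80.0% of its substrate.

2. Substrate and reagent together. The north run has the same difference, 0.0800 M. By hand, it is therefore the south-west run after 0.160 M has been used, but with no target in it. Between 2.0 min and 5.8 min the north run climbed at 0.0101 M min⁻¹. Over its last interval, near the matching point, the south-west run climbed at 0.0107 M min⁻¹. The ratio is 0.944, so I said alike: the rate seemed to follow what the flask holds, not its age.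

3. Substrate alone. The west run has 3.00 times the substrate of the south-west run and, in the readings at 3.4 min, 2.03 times its target, an average order of 0.646. That is an average over the whole span between the two charges, so I did not take it as the local order asked.

4. Catalyst. By hand, half the catalyst would give half the rate if each catalyst worked independently. The south-east run instead held 0.1301 M at 17 min, a level that the south-west run passed, between its readings, at 10.7 min, so by these readings its clock ran at 0.631 of the south-west one. That defines the clock exponent, the power to which a ratio of catalyst charges is raised to give the ratio of rates at equal charges of substrate and reagent: 0.664.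

5. Time. By steps 1 and 2, the north-east run should pass through the south-west run's states on a slower clock, with factor 0.358. Its 17 min then equals 6.08 min of the south-west run. Between the readings at 5.8 min and 9.9 min, that gives 0.0767 M, well under the ceiling. This is 19.2% of the substrate, with the exponent stretched below the charges tried.

6. The forecast gave a substrate order of 0.6, a catalyst order of 0.6, alike and 19.5%, against my 19.2%, holding that “product has little effect and the catalyst survives”.

7. The north-east run gave 18.9%, with a substrate order of 2.0, a catalyst order of 0.62 and alike.

    free catalyst + substrate → catalyst-substrate complex (42.60 M⁻¹ min⁻¹)
    catalyst-substrate complex + reagent → loaded catalyst (499.2 M⁻¹ min⁻¹)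
    loaded catalyst → target + free catalyst (41.64 min⁻¹)
    2 free catalyst ⇌ resting dimer, settled at all times (475.0 M⁻¹)
    substrate + reagent ⇌ idle substrate-reagent adduct, settled at all times (34.70 M⁻¹)

The catalyst order at the south-west charge, 0.62, stands beside my clock exponent of 0.664. Put on the earlier south-east reading, which did not go into it, the exponent turns that run's 9.9 min into 6.25 min of the south-west run, where the south-west readings give 0.0787 M; the south-east reading at that time was 0.0806 M.

All runs are simulated from invented constants; scatter was added.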